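## Structural features

The target is a lariciresinol-type lignan built on one oxolane ring (O1, C2, C3, C4, C5). C2 carries a 4-hydroxy-3,5-dimethoxyphenyl (syringyl) ring, C3 a CH2O arm (C9) esterified with (E)-ferulic acid, C4 a 4-hydroxy-3-methoxybenzyl arm (C7' with its guaiacyl ring), and C5 is an unsubstituted CH2. The stereocentres C2 (S), C3 (R) and C4 (R) are contiguous: the C2 aryl group is trans to the C9 arm, and the C9 and C7' arms are cis. Fragile elements are the three free phenols (oxidation, competition in any acylation), the C2–O1 bond (benzylic to an oxygen-rich arene, so it ionises under acid) and the conjugated ferulate ester (no strong nucleophiles, no hydrogenation). The real difficulty is to place two carbon arms cis on C3 and C4 beside a trans C2 aryl group in one absolute sense, and then to acylate the only aliphatic hydroxyl. The key step uses the 1,4-relation of C9 and C7' across the C3–C4 bond: joined as C9=C7' they complete a cyclobutene fused to the oxolane, which is the (2+2) adduct of an aryl alkyne and the C3=C4 bond of a 2-aryl-2,5-dihydrofuran. That four-membered ring can only be cis-fused, which fixes the arms cis, and the C2 aryl group is already present to steer the face.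

## Logic of the disconnections

**18 to 16 and 17.** The C9–O bond of the ester is cut first. The cinnamate is the part least tolerant of base, ozone and hydride, so it should arrive last. This leaves the bare core 16 and the commercial acid 17. The forward step must esterify one aliphatic hydroxyl beside three phenols without protecting groups; a Mitsunobu reaction does this because only the carboxyl group is acidic enough and only C9–OH can be activated.

**16 to 15.** The aryl O–acyl and aryl O–Si bonds are cut. Both phenol masks are needed up to the deoxygenation, but they must go before the ester exists, because a hindered aryl pivalate cannot be cleaved safely beside a cinnamate. The forward step must be one basic operation that touches no stereocentre.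

**15 to 14.** C7'–H is traced back to C7'–OH. The oxygen at C7' is what the cleavage of the four-membered ring leaves behind. The forward step must ionise the C7' carbinol while the equally benzylic C2–O bond stays; the silyloxy donor on the C7' ring and the acyloxy group on the C2 ring provide that difference.

**14 to 11 (through 13 and 12).** C9 and C7' are reconnected as a double bond. Two cis arms become one ring, so the C3/C4 relation no longer has to be set on its own. The forward cleavage must spare the arenes, and the cis 1,4-dicarbonyl stage 13 must be reduced before C3 or C4 epimerises.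

**11 to 7 and 10.** C3–C9 and C4–C7' are cut together. Three stereocentres fall to one (C2), and the molecule splits into two fragments of similar size. The forward step needs addition anti to the C2 aryl group, the alkyne orientation that puts the aryl-bearing carbon on C4, suppression of alkyne self-reaction, and an intact C2–O bond.

**7 to 5 and 6.** The C2–aryl bond is cut. An enantioselective Heck arylation delivers the 2,5-dihydrofuran directly from a bulk chemical. The forward step needs enantioface control, no migration of the double bond, and a triflate leaving group for the cationic pathway.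

**5 to 4 to 2 to 1.** The O–S bond is cut, the aryl C–O bond is traced back to the aryl C–CHO bond, and the pivalate is removed. Compound 1 already has the full substitution pattern. The forward oxidation needs aryl rather than hydride migration, and the formate must be cleaved without loss of the pivalate.

**10 to 9 to 8.** The terminal alkyne carbon and the O–Si bond are removed. The forward homologation must run under conditions that leave an aryl silyl ether intact.

## Other disconnections considered

**Alternative 1:** The cut removes C2–C3 and C4–C5 together, a (3+2) disconnection into a carbonyl ylide (C2, O1, C5) and a C3=C4 dipolarophile in which C9 and C7' are tied up as the lactone of the γ-aryl butenolide A1. Forward, CsF triggers desilylation and chloride loss from the α-chloro (trimethylsilyl)methyl ether A2 (ylide generation), and the dipole adds to A1 anti to its γ-aryl group to give the cis-fused furofuranone A3.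
- In its favour: the ring, two C–C bonds and C2, C3, C4 arise in one step. The cis fusion secures the cis arms just as the cyclobutene does, so the two plans are equal there. Cycloaddition of such ylides to electron-poor alkenes is an established reaction type, so this key step is better precedented than the cobalt step.
- Against it here: the ylide is unsymmetrical, so its orientation is as open as the alkyne orientation in the chosen plan. The exo or endo placement of the C2 aryl group, which decides C2/C3 trans, is enforced by nothing, whereas the chosen plan sets C2 beforehand. A1 should racemise easily by enolisation toward a furan under basic fluoride. Afterwards the benzylic lactone C7'–O bond must be hydrogenolysed beside the benzylic C2–O bond, and the freed C9 carboxyl group reduced.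
- Step economy: about equal, since the redox corrections after the key step cost what ozonolysis and deoxygenation cost.

**Alternative 2:** The cut is O1–C2. Forward, two-electron anodic oxidation of the free syringyl phenol of the seco-diol A4 makes C2 electrophilic (quinone methide formation), and the hydroxyl of the C5 arm adds to give the mono-silylated core alcohol A5.
- In its favour: the closure is biomimetic and its regiochemistry is unambiguous, because only the five-membered ring can form; this is better than the chosen plan, whose regiocontrol is unproven. C2 should settle trans to C3 under thermodynamic control. A5 already has the free C9 hydroxyl, so the end game is shorter and needs neither ozone nor a benzylic deoxygenation.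
- Against it here: C3 and C4 are not made by the key step and must be built into A4 by a longer acyclic sequence, so the stereochemical problem is moved, not solved. The phenol of A5 is as oxidisable as that of A4, so over-oxidation and solvent capture threaten. Selective oxidation of the syringyl ring over the silylated guaiacyl ring rests on a modest difference in potential.
- Comparison: a cationic closure under thermodynamic control against a metal-templated suprafacial addition under kinetic control. The chosen plan is shorter before the key step, the alternative shorter after it, and the total should favour the chosen plan by a few steps.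

**Alternative 3:** The cut is O1–C5, with the C4 benzyl arm traced back to a C4 ketone. Forward, Ph3PAuNTf2 (monovalent gold) and a pyridine N-oxide oxidise the terminal alkyne of the anti homopropargylic alcohol A6, and the C2 hydroxyl closes onto C5 by O–H insertion to give the furanone A7.
- In its favour: oxidative gold cyclisation of homopropargylic alcohols to oxolan-3-ones is an established reaction type with no regiochemical ambiguity, so this key step is better precedented than the cobalt step. C2 and C3 can be set in A6 by a reliable anti-selective aldehyde propargylation.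
- Against it here: C4 and its arm are still missing after the key step. The arm must be attached by olefination of an enolisable ketone whose C3 carries a β-silyloxymethyl group (β-elimination and C3 epimerisation threaten). The subsequent hydrogenation must add anti to the C3 arm while the benzylic C2–O bond survives. Lewis-acidic gold meets the same labile C2–O bond as cobalt does, so the plans are equal on that point and both need the pivalate.
- Comparison: the cis C3/C4 relation would rest on a substrate-controlled hydrogenation, whereas the chosen plan enforces it by ring fusion, which is the stronger control. The step count should be equal or slightly higher.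

Key step: step 7

Assumption: the (R)-tert-butyl phosphinooxazoline is taken to give the (S)-dihydrofuran, by analogy with the sense of induction of this ligand class with phenyl triflate; the antipodal ligand would be used if the sense proved opposite.

Remark on the structures: the dihydrofuran 7 (S at C2) and the cycloadduct 11 map onto the target configuration without change, so no structure needed correction. The design changes are three: the phenol masks are removed before, not after, the esterification; a borate replaces ZnI2 as halide abstractor in the key step; and the alkyne is added slowly.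

## Route

Step 1
Reactants: 1 syringaldehyde (4-hydroxy-3,5-dimethoxybenzaldehyde)
Product: 2 4-formyl-2,6-dimethoxyphenyl pivalate
Conditions: PivCl, Et3N, DMAP (cat.), CH2Cl2, 0 °C to rt
Reagents that add atoms: pivaloyl chloride, CC(C)(C)C(Cl)=O
Why: DMAP-catalysed O-acylation of a hindered phenol; the pivalate is chosen because it is electron-withdrawing (it will protect the later C2–O bond from ionisation) and survives amine base, hydride at low temperature and acid.

Step 2
Reactants: 2 4-formyl-2,6-dimethoxyphenyl pivalate
Product: 4 4-hydroxy-2,6-dimethoxyphenyl pivalate, via aryl formate 3 (not isolated)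
Conditions: mCPBA, CH2Cl2, 40 °C; then Et3N (cat.), MeOH, 0 °C
Reagents that add atoms: mCPBA, OOC(=O)c1cccc(Cl)c1
Why: Baeyer–Villiger (Dakin-type) oxidation with migration of the oxygenated aryl group gives the formate, which methanolyses far faster than the hindered pivalate; the pivalate sits para to the new phenol, so no acyl migration is possible.

Step 3
Reactants: 4 4-hydroxy-2,6-dimethoxyphenyl pivalate
Product: 5 2,6-dimethoxy-4-[(trifluoromethylsulfonyl)oxy]phenyl pivalate
Conditions: Tf2O, pyridine, CH2Cl2, 0 °C
Reagents that add atoms: triflic anhydride, O=S(=O)(OS(=O)(=O)C(F)(F)F)C(F)(F)F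
Why: Standard O-sulfonylation of an unhindered phenol; the triflate is the leaving group that opens the cationic Heck pathway.

Step 4
Reactants: 5 2,6-dimethoxy-4-[(trifluoromethylsulfonyl)oxy]phenyl pivalate; 6 2,3-dihydrofuran
Product: 7 (S)-2-[3,5-dimethoxy-4-(pivaloyloxy)phenyl]-2,5-dihydrofuran
Conditions: Pd2(dba)3 (2.5 mol%), (R)-4-tert-butyl-2-[2-(diphenylphosphino)phenyl]-4,5-dihydrooxazole (6 mol%), iPr2NEt, THF, 70 °C, sealed vessel, 6 in excess
Reagents that add atoms: none
Why: Enantioselective intermolecular Heck arylation: the cationic aryl palladium species from zerovalent palladium and the triflate adds the aryl group to C2 and palladium to C3 on the enantioface chosen by the P,N ligand, and syn β-hydride elimination toward C4 gives the C3=C4 alkene; with this ligand class the alkene is released without re-insertion, so the double bond does not migrate, and C2 (S) is set under catalyst control.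

Step 5
Reactants: 8 vanillin (4-hydroxy-3-methoxybenzaldehyde)
Product: 9 3-methoxy-4-(triisopropylsilyloxy)benzaldehyde
Conditions: TIPSCl, imidazole, DMF, rt
Reagents that add atoms: triisopropylsilyl chloride, CC(C)[Si](Cl)(C(C)C)C(C)C
Why: Imidazole-mediated silylation of a phenol; the bulky silyl ether is a strong para donor (needed in step 9) and tolerates organolithium, ozone at low temperature and trifluoroacetic acid.

Step 6
Reactants: 9 3-methoxy-4-(triisopropylsilyloxy)benzaldehyde
Product: 10 4-ethynyl-2-methoxyphenyl triisopropylsilyl ether
Conditions: Me3SiCHN2, n-BuLi, THF, −78 °C; then 9, −78 °C to rt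
Reagents that add atoms: trimethylsilyldiazomethane, C[Si](C)(C)C=[N+]=[N-]
Why: Colvin-type one-carbon homologation: the lithiated diazo reagent adds to the aldehyde, Peterson elimination and loss of N2 give an alkylidene carbene that rearranges by 1,2-hydride shift to the terminal alkyne; the cold aprotic conditions spare the aryl silyl ether, which carbonate in methanol might not.

Step 7
Reactants: 7 (S)-2-[3,5-dimethoxy-4-(pivaloyloxy)phenyl]-2,5-dihydrofuran; 10 4-ethynyl-2-methoxyphenyl triisopropylsilyl ether
Product: 11 (1S,2S,5S)-2-[3,5-dimethoxy-4-(pivaloyloxy)phenyl]-6-[3-methoxy-4-(triisopropylsilyloxy)phenyl]-3-oxabicyclo[3.2.0]hept-6-ene (cis-fused; C2 aryl group anti to the cyclobutene)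
Conditions: CoBr2(dppp) (10 mol%), Zn (20 mol%), NaB[C6H3(CF3)2]4 (15 mol%), CH2Cl2, rt; 10 (1.3 equiv) added over 8 h
Reagents that add atoms: none
Why: Proposed new method: Zn reduces CoBr2(dppp) to monovalent cobalt and the borate abstracts bromide, so a cationic (dppp)Co centre binds alkyne 10 and the C3=C4 alkene of 7, oxidative cyclisation gives a cobaltacyclopentene of trivalent cobalt, and C–C reductive elimination closes the cyclobutene and returns monovalent cobalt. The closest known reaction type is the cobalt-catalysed (2+2) cycloaddition of alkynes with cyclopentene-type alkenes to cyclobutenes (and the (2+2) of terminal aryl alkynes with alkenes under monovalent gold); new here is the unsymmetrical 2-aryl-2,5-dihydrofuran, on which the orientation of the alkyne matters. The four-membered ring is closed by reductive elimination from the five-membered metallacycle, a ring contraction at the metal, and because both new bonds (C3–C9 and C4–C7') form on one face of the alkene the ring fusion can only be cis. C3 and C4 are set by the C2 aryl group, which blocks one face of the nearly flat dihydrofuran so that cobalt and alkyne approach anti to it (substrate control, C2/C3 trans). Regioselectivity is required: in the oxidative cyclisation the ligated cobalt and the aryl-bearing alkyne carbon should take the unhindered C4 while the small CH terminus bonds to C3 next to the C2 aryl group, which is why the alkyne is kept terminal. Slow addition of 10 keeps its concentration low against cyclotrimerisation, and the bicyclic metallacycle should disfavour syn β-hydride elimination (Alder-ene path), as with cyclopentene. The pivalate and the two meta methoxy groups make the C2 aryl ring a poor cation stabiliser, and the borate replaces a zinc halide as halide abstractor, so the allylic, benzylic C2–O bond meets as little Lewis acid as possible.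

Step 8
Reactants: 11 (1S,2S,5S)-2-[3,5-dimethoxy-4-(pivaloyloxy)phenyl]-6-[3-methoxy-4-(triisopropylsilyloxy)phenyl]-3-oxabicyclo[3.2.0]hept-6-ene
Product: 14 (2S,3R,4R)-2-[3,5-dimethoxy-4-(pivaloyloxy)phenyl]-3-(hydroxymethyl)-4-{hydroxy[3-methoxy-4-(triisopropylsilyloxy)phenyl]methyl}oxolane (both C7' epimers), via ozonide 12 (not isolated), via keto aldehyde 13 (not isolated)
Conditions: O3, CH2Cl2, −78 °C (Sudan Red 7B end point); PPh3, −78 to −20 °C; then NaBH4, MeOH, −20 to 0 °C
Reagents that add atoms: ozone, [O-][O+]=O
Why: Ozonolysis (Criegee mechanism) of the strained, electron-rich styrenyl C9=C7' bond should be far faster than attack on the acylated and silylated arenes; PPh3 reduces ozonide 12 to keto aldehyde 13 and NaBH4 reduces both carbonyl groups at once, before C3 or C4 can epimerise. The C7' carbinol forms as an epimer mixture, which does not matter because that centre is removed in step 9.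

Step 9
Reactants: 14 (2S,3R,4R)-2-[3,5-dimethoxy-4-(pivaloyloxy)phenyl]-3-(hydroxymethyl)-4-{hydroxy[3-methoxy-4-(triisopropylsilyloxy)phenyl]methyl}oxolane
Product: 15 (2S,3R,4R)-2-[3,5-dimethoxy-4-(pivaloyloxy)phenyl]-3-(hydroxymethyl)-4-[3-methoxy-4-(triisopropylsilyloxy)benzyl]oxolane
Conditions: Et3SiH, CF3CO2H, CH2Cl2, −40 to 0 °C; then NaHCO3, MeOH/H2O, rt
Reagents that add atoms: none
Why: Ionic hydrogenation: the acid ionises the secondary benzylic C7'–OH to a cation stabilised by the para silyloxy group and Et3SiH delivers hydride; capture of that cation by the C9 hydroxyl is reversible under the acid and is drained by hydride transfer. The C2–O bond should survive because its aryl ring carries a para acyloxy group and only meta methoxy groups; the bicarbonate wash frees any C9 trifluoroacetate.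

Step 10
Reactants: 15 (2S,3R,4R)-2-[3,5-dimethoxy-4-(pivaloyloxy)phenyl]-3-(hydroxymethyl)-4-[3-methoxy-4-(triisopropylsilyloxy)benzyl]oxolane
Product: 16 (2S,3R,4R)-2-(4-hydroxy-3,5-dimethoxyphenyl)-4-(4-hydroxy-3-methoxybenzyl)-3-(hydroxymethyl)oxolane
Conditions: KOH, MeOH/THF/H2O, 45 °C, argon; then HCl (aq.) to pH 5
Reagents that add atoms: none
Why: Hydroxide cleaves the aryl pivalate (acyl substitution) and the aryl silyl ether (attack at silicon with a phenoxide leaving group) in one operation; the alkyl C–O bonds and the three stereocentres are inert to base, and air is excluded because electron-rich phenolates autoxidise.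

Step 11
Reactants: 16 (2S,3R,4R)-2-(4-hydroxy-3,5-dimethoxyphenyl)-4-(4-hydroxy-3-methoxybenzyl)-3-(hydroxymethyl)oxolane; 17 (E)-ferulic acid
Product: 18 [(2S,3R,4R)-2-(4-hydroxy-3,5-dimethoxyphenyl)-4-(4-hydroxy-3-methoxybenzyl)oxolan-3-yl]methyl (E)-3-(4-hydroxy-3-methoxyphenyl)prop-2-enoate
Conditions: PPh3, DIAD, THF, 0 °C to rt
Reagents that add atoms: none
Why: Mitsunobu esterification: the betaine is protonated by the carboxylic acid, the only sufficiently acidic partner (the phenols are weaker by about five pKa units), and only the aliphatic C9 hydroxyl can form an alkoxyphosphonium ion, so the carboxylate displaces at the primary carbon and the three phenols stay free; C9 is not a stereocentre and the E alkene is untouched.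

## Compound list

1 | syringaldehyde (4-hydroxy-3,5-dimethoxybenzaldehyde) | COc1cc(C=O)cc(OC)c1O | starting material
2 | 4-formyl-2,6-dimethoxyphenyl pivalate | COc1cc(C=O)cc(OC)c1OC(=O)C(C)(C)C | intermediate
3 | 4-(formyloxy)-2,6-dimethoxyphenyl pivalate | COc1cc(OC=O)cc(OC)c1OC(=O)C(C)(C)C | intermediate
4 | 4-hydroxy-2,6-dimethoxyphenyl pivalate | COc1cc(O)cc(OC)c1OC(=O)C(C)(C)C | intermediate
5 | 2,6-dimethoxy-4-[(trifluoromethylsulfonyl)oxy]phenyl pivalate | COc1cc(OS(=O)(=O)C(F)(F)F)cc(OC)c1OC(=O)C(C)(C)C | intermediate
6 | 2,3-dihydrofuran | C1=COCC1 | starting material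
7 | (S)-2-[3,5-dimethoxy-4-(pivaloyloxy)phenyl]-2,5-dihydrofuran | O1CC=C[C@H]1c1cc(OC)c(OC(=O)C(C)(C)C)c(OC)c1 | intermediate
8 | vanillin (4-hydroxy-3-methoxybenzaldehyde) | COc1cc(C=O)ccc1O | starting material
9 | 3-methoxy-4-(triisopropylsilyloxy)benzaldehyde | COc1cc(C=O)ccc1O[Si](C(C)C)(C(C)C)C(C)C | intermediate
10 | 4-ethynyl-2-methoxyphenyl triisopropylsilyl ether | C#Cc1ccc(O[Si](C(C)C)(C(C)C)C(C)C)c(OC)c1 | intermediate
11 | (1S,2S,5S)-2-[3,5-dimethoxy-4-(pivaloyloxy)phenyl]-6-[3-methoxy-4-(triisopropylsilyloxy)phenyl]-3-oxabicyclo[3.2.0]hept-6-ene | C=1[C@H]2[C@@H](C=1c3ccc(O[Si](C(C)C)(C(C)C)C(C)C)c(OC)c3)CO[C@@H]2c2cc(OC)c(OC(=O)C(C)(C)C)c(OC)c2 | intermediate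
12 | ozonide of 11 (1,2,4-trioxolane spanning C9 and C7'; C2, C3, C4 as in 11; acetal carbons undefined) | O1OC2(c3ccc(O[Si](C(C)C)(C(C)C)C(C)C)c(OC)c3)OC1[C@H]1[C@@H]2CO[C@@H]1c1cc(OC)c(OC(=O)C(C)(C)C)c(OC)c1 | intermediate
13 | (2S,3S,4R)-2-[3,5-dimethoxy-4-(pivaloyloxy)phenyl]-4-[3-methoxy-4-(triisopropylsilyloxy)benzoyl]oxolane-3-carbaldehyde | O=C[C@H]2[C@@H](C(=O)c3ccc(O[Si](C(C)C)(C(C)C)C(C)C)c(OC)c3)CO[C@@H]2c2cc(OC)c(OC(=O)C(C)(C)C)c(OC)c2 | intermediate
14 | (2S,3R,4R)-2-[3,5-dimethoxy-4-(pivaloyloxy)phenyl]-3-(hydroxymethyl)-4-{hydroxy[3-methoxy-4-(triisopropylsilyloxy)phenyl]methyl}oxolane, both C7' epimers | OC[C@H]2[C@@H](C(O)c3ccc(O[Si](C(C)C)(C(C)C)C(C)C)c(OC)c3)CO[C@@H]2c2cc(OC)c(OC(=O)C(C)(C)C)c(OC)c2 | intermediate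
15 | (2S,3R,4R)-2-[3,5-dimethoxy-4-(pivaloyloxy)phenyl]-3-(hydroxymethyl)-4-[3-methoxy-4-(triisopropylsilyloxy)benzyl]oxolane | OC[C@H]2[C@@H](Cc3ccc(O[Si](C(C)C)(C(C)C)C(C)C)c(OC)c3)CO[C@@H]2c2cc(OC)c(OC(=O)C(C)(C)C)c(OC)c2 | intermediate
16 | (2S,3R,4R)-2-(4-hydroxy-3,5-dimethoxyphenyl)-4-(4-hydroxy-3-methoxybenzyl)-3-(hydroxymethyl)oxolane | OC[C@H]2[C@@H](Cc3ccc(O)c(OC)c3)CO[C@@H]2c2cc(OC)c(O)c(OC)c2 | intermediate
17 | (E)-ferulic acid | COc1cc(/C=C/C(O)=O)ccc1O | starting material
18 | [(2S,3R,4R)-2-(4-hydroxy-3,5-dimethoxyphenyl)-4-(4-hydroxy-3-methoxybenzyl)oxolan-3-yl]methyl (E)-3-(4-hydroxy-3-methoxyphenyl)prop-2-enoate | COc1cc(/C=C/C(=O)OC[C@H]2[C@@H](Cc3ccc(O)c(OC)c3)CO[C@@H]2c2cc(OC)c(O)c(OC)c2)ccc1O | target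

## Step count and least certain steps

Total: 11 steps. Longest linear sequence: 9 steps (1 → 2 → 4 → 5 → 7 → 11 → 14 → 15 → 16 → 18, that is steps 1, 2, 3, 4, 7, 8, 9, 10, 11); the alkyne branch (steps 5 and 6) joins at step 7.

**Step 7 (key step, proposed new method).**
- What may go wrong: the alkyne may add in the reverse orientation, because the steric difference between C3 and C4 is modest and there is no electronic bias. Cyclotrimerisation of the terminal alkyne may outrun the cycloaddition, because monovalent cobalt also catalyses it. Cobalt hydride species may shift the C3=C4 double bond.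
- Fallback (known reactions only, no cycloaddition; sets out from 9 and 2, returns at 16):
  - Stobbe condensation of 9 with dimethyl succinate (KOtBu, tBuOH/THF) should give the (E)-benzylidenesuccinic half-ester F1.
  - Asymmetric hydrogenation (Rh(cod)2BF4 with the enantiomer of a DuPhos-type bisphosphine that leads to the R acid, H2, MeOH) gives the (R)-benzylsuccinic half-ester F2.
  - Reduction of the ester group of its potassium salt with Ca(BH4)2 and acidification closes the (R)-β-benzyl-γ-butyrolactone F3.
  - Its lithium enolate (LiN(SiMe3)2, THF, −78 °C) adds to aldehyde 2 anti to the benzyl group and gives the trans aldol lactone F4 (carbinol epimers).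
  - LiAlH4 reduces the lactone and removes the pivalate, giving the phenolic triol F5.
  - A trace of camphorsulfonic acid in CH2Cl2 induces loss of the para-hydroxybenzylic hydroxyl (quinone methide formation) and 5-exo capture by the hydroxyl of the arm on C4. This closes the oxolane with the aryl group trans to the C9 arm, as the mono-silylated core alcohol F6 (the same compound as A5).
  - Bu4NF in THF then gives 16.
  - The trans lactone maps onto cis C9/C7' arms in the oxolane, so all three stereocentres derive from the hydrogenation catalyst.

**Step 9.**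
- What may go wrong: competing ionisation of the C2–O bond (ring opening, over-reduction) and unproductive capture of the C7' cation by the C9 hydroxyl, because both benzylic positions are activated and the hydroxyl sits cis to the cation.
- Fallback (radical path, no cation; sets out from 14, returns at 16):
  - Selective acetylation of the primary hydroxyl (AcCl, 2,4,6-collidine, CH2Cl2, −78 °C) gives the C9 acetate F7.
  - 1,1'-Thiocarbonyldiimidazole converts the benzylic hydroxyl into the thiocarbonylimidazolide F8.
  - Bu3SnH and AIBN in toluene at 90 °C (Barton–McCombie deoxygenation) give the deoxygenated acetate F9.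
  - The conditions of step 10 then remove acetate, pivalate and silyl group together and give 16.

**Step 4.**
- What may go wrong: slow oxidative addition of the oxygen-rich triflate, erosion of enantioselectivity, or partial double-bond migration, because the substrate is more hindered and more electron-rich than the usual aryl triflates.
- Fallback (sets out from 2, returns at 7):
  - Enantioselective addition of divinylzinc (from vinylmagnesium bromide and ZnCl2) to 2 with a chiral β-amino alcohol catalyst of the morpholinoisoborneol type, in the enantiomeric form that gives the S carbinol, should give the (S)-allylic alcohol F10.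
  - O-allylation (NaH, allyl bromide, Bu4NI, THF, 0 °C) gives the allyl ether F11.
  - Ring-closing metathesis with the second-generation Grubbs catalyst RuCl2(H2IMes)(PCy3)(=CHPh) in CH2Cl2 at 40 °C closes the dihydrofuran 7.

**Step 11.**
- What may go wrong: competing O-alkylation or O-acylation of the phenols and incomplete conversion of the β-branched primary alcohol, because three phenols are present in the two partners.
- Fallback (protecting-group route; sets out from 16 and 17, returns at 18):
  - Acetylation of the phenolates only (Ac2O, aqueous NaOH, 0 °C, Schotten–Baumann conditions) gives the bis(aryl acetate) F12 with C9–OH free.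
  - 17 is acetylated (Ac2O, pyridine) to 4-O-acetylferulic acid F13.
  - Carbodiimide coupling (EDC hydrochloride, DMAP, CH2Cl2) gives the triacetate F14.
  - Pyrrolidine in CH2Cl2 at 0 °C cleaves the three aryl acetates by aminolysis, leaves the alkyl cinnamate and gives 18.

**Step 2.**
- What may go wrong: hydride migration instead of aryl migration (oxidation to the benzoic acid), because the para acyloxy group is only a weak donor and the methoxy groups are meta to the migrating carbon.
- Fallback (sets out from 1, returns at 5):
  - Dakin oxidation of 1 (H2O2, aqueous NaOH, 0 °C, argon) gives 2,6-dimethoxybenzene-1,4-diol F15.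
  - The unhindered and more acidic hydroxyl is sulfonylated with PhNTf2 and Et3N (one equivalent each, CH2Cl2, 0 °C) to the monotriflate F16.
  - Pivaloylation of the remaining hindered phenol (PivCl, Et3N, DMAP) gives 5.

## Further compounds

F1 | step 7 | (E)-4-[3-methoxy-4-(triisopropylsilyloxy)phenyl]-3-(methoxycarbonyl)but-3-enoic acid | COC(=O)/C(CC(O)=O)=C/c1ccc(O[Si](C(C)C)(C(C)C)C(C)C)c(OC)c1
F2 | step 7 | (R)-3-(methoxycarbonyl)-4-[3-methoxy-4-(triisopropylsilyloxy)phenyl]butanoic acid | OC(=O)C[C@@H](Cc1ccc(O[Si](C(C)C)(C(C)C)C(C)C)c(OC)c1)C(=O)OC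
F3 | step 7 | (R)-4-[3-methoxy-4-(triisopropylsilyloxy)benzyl]dihydrofuran-2(3H)-one | O=C1C[C@@H](Cc2ccc(O[Si](C(C)C)(C(C)C)C(C)C)c(OC)c2)CO1
F4 | step 7 | trans aldol lactone, (3S,4R)-3-{hydroxy[3,5-dimethoxy-4-(pivaloyloxy)phenyl]methyl}-4-[3-methoxy-4-(triisopropylsilyloxy)benzyl]dihydrofuran-2(3H)-one, carbinol epimers | O=C1[C@H](C(O)c2cc(OC)c(OC(=O)C(C)(C)C)c(OC)c2)[C@@H](Cc2ccc(O[Si](C(C)C)(C(C)C)C(C)C)c(OC)c2)CO1
F5 | step 7 | phenolic triol, 2-[hydroxy(4-hydroxy-3,5-dimethoxyphenyl)methyl]-3-[3-methoxy-4-(triisopropylsilyloxy)benzyl]butane-1,4-diol, carbinol epimers | OC[C@H](C(O)c1cc(OC)c(O)c(OC)c1)[C@@H](Cc1ccc(O[Si](C(C)C)(C(C)C)C(C)C)c(OC)c1)CO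
F6 | step 7 | (2S,3R,4R)-2-(4-hydroxy-3,5-dimethoxyphenyl)-3-(hydroxymethyl)-4-[3-methoxy-4-(triisopropylsilyloxy)benzyl]oxolane | OC[C@H]1[C@@H](Cc2ccc(O[Si](C(C)C)(C(C)C)C(C)C)c(OC)c2)CO[C@@H]1c1cc(OC)c(O)c(OC)c1
F7 | step 9 | C9 acetate of 14 | CC(=O)OC[C@H]2[C@@H](C(O)c3ccc(O[Si](C(C)C)(C(C)C)C(C)C)c(OC)c3)CO[C@@H]2c2cc(OC)c(OC(=O)C(C)(C)C)c(OC)c2
F8 | step 9 | C7' O-(imidazol-1-ylthiocarbonyl) derivative of F7 | CC(=O)OC[C@H]2[C@@H](C(OC(=S)n4ccnc4)c3ccc(O[Si](C(C)C)(C(C)C)C(C)C)c(OC)c3)CO[C@@H]2c2cc(OC)c(OC(=O)C(C)(C)C)c(OC)c2
F9 | step 9 | C9 acetate of 15 | CC(=O)OC[C@H]2[C@@H](Cc3ccc(O[Si](C(C)C)(C(C)C)C(C)C)c(OC)c3)CO[C@@H]2c2cc(OC)c(OC(=O)C(C)(C)C)c(OC)c2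
F10 | step 4 | (S)-1-[3,5-dimethoxy-4-(pivaloyloxy)phenyl]prop-2-en-1-ol | C=C[C@H](O)c1cc(OC)c(OC(=O)C(C)(C)C)c(OC)c1
F11 | step 4 | (S)-4-[1-(allyloxy)prop-2-en-1-yl]-2,6-dimethoxyphenyl pivalate | C=C[C@H](OCC=C)c1cc(OC)c(OC(=O)C(C)(C)C)c(OC)c1
F12 | step 11 | bis(aryl acetate) of 16 | OC[C@H]2[C@@H](Cc3ccc(OC(C)=O)c(OC)c3)CO[C@@H]2c2cc(OC)c(OC(C)=O)c(OC)c2
F13 | step 11 | (E)-4-O-acetylferulic acid | COc1cc(/C=C/C(O)=O)ccc1OC(C)=O
F14 | step 11 | triacetate of 18 | COc1cc(/C=C/C(=O)OC[C@H]2[C@@H](Cc3ccc(OC(C)=O)c(OC)c3)CO[C@@H]2c2cc(OC)c(OC(C)=O)c(OC)c2)ccc1OC(C)=O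
F15 | step 2 | 2,6-dimethoxybenzene-1,4-diol | COc1cc(O)cc(OC)c1O
F16 | step 2 | 4-hydroxy-3,5-dimethoxyphenyl trifluoromethanesulfonate | COc1cc(OS(=O)(=O)C(F)(F)F)cc(OC)c1O
A1 | alternative 1 | (S)-5-[4-(benzyloxy)-3-methoxyphenyl]furan-2(5H)-one | O=C1C=C[C@H](O1)c1ccc(OCc2ccccc2)c(OC)c1
A2 | alternative 1 | 2-(benzyloxy)-5-{chloro[(trimethylsilyl)methoxy]methyl}-1,3-dimethoxybenzene | ClC(OC[Si](C)(C)C)c1cc(OC)c(OCc2ccccc2)c(OC)c1
A3 | alternative 1 | cis-fused furofuranone (lactone of C9 onto C7', both phenols as benzyl ethers) | O=C3[C@H]2[C@@H]([C@H](O3)c4ccc(OCc5ccccc5)c(OC)c4)CO[C@@H]2c2cc(OC)c(OCc3ccccc3)c(OC)c2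
A4 | alternative 2 | (2R,3R)-2-(4-hydroxy-3,5-dimethoxybenzyl)-3-[3-methoxy-4-(triisopropylsilyloxy)benzyl]butane-1,4-diol | OC[C@H](Cc1cc(OC)c(O)c(OC)c1)[C@@H](Cc1ccc(O[Si](C(C)C)(C(C)C)C(C)C)c(OC)c1)CO
A5 | alternative 2 | (2S,3R,4R)-2-(4-hydroxy-3,5-dimethoxyphenyl)-3-(hydroxymethyl)-4-[3-methoxy-4-(triisopropylsilyloxy)benzyl]oxolane | OC[C@H]1[C@@H](Cc2ccc(O[Si](C(C)C)(C(C)C)C(C)C)c(OC)c2)CO[C@@H]1c1cc(OC)c(O)c(OC)c1
A6 | alternative 3 | (1S,2R)-2-[(tert-butyldiphenylsilyloxy)methyl]-1-[3,5-dimethoxy-4-(pivaloyloxy)phenyl]but-3-yn-1-ol | CC(C)(C)[Si](c1ccccc1)(c1ccccc1)OC[C@H]([C@H](O)c1cc(OC)c(OC(=O)C(C)(C)C)c(OC)c1)C#C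
A7 | alternative 3 | trans-2-[3,5-dimethoxy-4-(pivaloyloxy)phenyl]-3-[(tert-butyldiphenylsilyloxy)methyl]oxolan-4-one | CC(C)(C)[Si](c1ccccc1)(c1ccccc1)OC[C@H]1C(=O)CO[C@@H]1c1cc(OC)c(OC(=O)C(C)(C)C)c(OC)c1
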